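The ratio I began with was target late over target on the plateau. The earlier runs averaged a reading of 90.8 % at 30.0 min against 91.2 % at 8.00 min and 15.0 min, a ratio of 0.996.

| flask | substrate | remark | time |
|---|---|---|---|
| epsilon | 1.5 M | run made earlier |  |
| gamma | 1 M | run made earlier |  |
| delta | 2.2 M | run made earlier |  |
| dusk | 1.5 M | everything together in a closed stirred flask, run for 30 min | 30 min |
| dawn | 1.5 M | one stirred flow tank at steady state, fed with the mixture as stated, mean residence time 30 min |  |
| autumn | 1.5 M | a single well-mixed tank run continuously and read at steady state, 150 min in it on average |  |

- epsilon (time / min: target / %, substrate / %): 2.50: 82.6, 6.9; 8.00: 89.8, 0; 15.0: 92.1, 0; 20.0: 91.7, 2.1; 30.0: 90.5, 0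
- gamma (time / min: target / %, substrate / %): 2.50: 81.9, 6.8; 8.00: 91.2, 0; 15.0: 89.2, 1.1; 20.0: 90.2, 1.1; 30.0: 92.4, 0.4
- delta (time / min: target / %, substrate / %): 2.50: 83.0, 7.7; 5.00: 91.9, 0; 8.00: 92.6, 0.6; 15.0: 92.4, 0.8; 30.0: 89.6, 1.1

(readings scatter by 1 percentage point)

1. the set-up with the highest amount of target at the outlet or at the end, in percent of the substrate put in ("none" if the first two lie within 2 percentage points) (dusk / dawn / autumn / none)
2. amount of target at the outlet or at the end, in percent of the substrate put in, dusk
3. amount of target at the outlet or at the end, in percent of the substrate put in, dawn
4. amount of target at the outlet or at the end, in percent of the substrate put in, autumn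

- the stated concentrations are those of everything mixed, before any reaction; amounts are the same in each set-up
- the earlier runs were read with a standard deviation of 1 percentage point
- what may be going on: substrate -> target; substrate <-> intermediate A; intermediate A -> intermediate B; intermediate B -> side product; target -> over-reaction product
- the earlier runs were made in a closed, stirred flask

Target at 2.50 min read from 81.9 % to 83.0 % across the charges, and I treated the steps as first order. Pooling the readings at both plateau times was as far as I could tighten by hand. The difference of the two means, 18.5 min apart, then carried a standard deviation of 0.71 percentage points. At two deviations, target's rate of loss to over-reaction lay between zero and 0.00107 min⁻¹, my loss ceiling. The loss count is that rate times the mean residence time, the turnovers of over-reaction in one stay, and a tank divides the plateau by one plus the count.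

For autumn, a count of zero gave the upper bound 91.2 %. A count of 0.160 gave the lower bound 78.6 %. Substrate read at 2.50 min gave a rate of 1.06 min⁻¹. Dawn's mean stay equals dusk's 30 min, so I reckoned that dawn left 3.06 % unconverted, which put my estimate of its ceiling at 88.4 %. I took dusk to repeat the earlier runs at 90.8 %, above that ceiling by more than the margin. My bracket for autumn still reached dusk's value, so I left open whether dusk won or the answer was none.

The forecast chose dusk, with 91 %, 88 % and 84 %: “the 150 min tank gives about 92%, divided by 1.1, so about 84%, which is uncertain”. Its autumn figure lay inside my bracket, and its dawn figure lay under my ceiling.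

The flasks gave 90.6 % in dusk, 87.5 % in dawn and 82.4 % in autumn, so dusk stood highest and the forecast held.

    substrate → target (k = 0.0200 s⁻¹)
    substrate ⇌ intermediate A (K = 0.390, k = 0.100 s⁻¹)
    intermediate A → intermediate B (k = 0.00410 s⁻¹)
    intermediate B → side product (k = 0.00400 s⁻¹)
    target → over-reaction product (k = 1.30 × 10⁻⁵ s⁻¹)

Target's half-life by over-reaction alone, 15 h, was far longer than dusk's 30 min. It was also longer than autumn's mean stay, which counted 0.117 turnovers, and the autumn tank stood above my lower bound. In the flow tank at ten times dawn's residence time, my loss ceiling gave a count of 0.321 and a lower bound of 69.1 %, and that tank held 74.9 %.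

The earlier runs and the new flask are simulated on assumed constants; the scatter is artificial.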